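**Retrosynthetic overview**
1. Target ⇐ bipyridyl-buffered MOM removal, MnO2 oxidation at C4 and desilylation of 35. The C8–C3′ bond of 35 comes from a copper-mediated anti-SN2′ coupling of bromoflavan 20 (fragment 1: 21 non-hydrogen atoms of the target) with heptenyl picolinate 31 (fragment 2: 22 atoms).
2. Fragment 1: ring A from resorcinol (ortho-lithiation/bromination fixes C8, Ir borylation/oxidation/methylation gives 5-OMe, Hoesch acylation). Ring C is closed as a chromone, ring B is added by Rh-catalysed asymmetric 1,4-addition (sets C2), and the ketone is masked as the cis 4-OTBS flavan.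
3. Fragment 2: alkenylzinc from alkyne 27 adds to aldehyde 21 (sets C1′ carbinol and the E-alkene). Alkyne 27 comes from a Heck-derived 3-arylpropanal by asymmetric propargylation (sets C5′).
4. Ring order: ring A (resorcinol) → ring C (step 7) → ring B attached (step 11) → side chain joined (step 21) → C4 ketone restored (step 23).

Assumption: the facial sense of the three catalyst-controlled steps (11, 17, 19) follows the published models for the parent substrates; these senses are assigned by analogy and from memory, not checked on these substrates, and the catalyst antipode would be used if a model compound showed the opposite sense.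

Abbreviations in names: MOMO = methoxymethoxy, TBSO = tert-butyldimethylsilyloxy, TMSO = trimethylsilyloxy; Fl = the aryl group of 20 bonded through C8, i.e. (2S,4S)-4-(TBSO)-5-methoxy-7-(MOMO)-2-[4-(MOMO)phenyl]chroman-8-yl. Side-chain carbons are C1′ (styryl CH) to C7′; C3′ is bonded to C8 and C5′ is the carbinol.

**Route**

Step 1
Reactants: 1 resorcinol
Product: 2 1,3-bis(methoxymethoxy)benzene
Conditions: NaH (2.4 equiv), MOMCl (2.4 equiv), DMF, 0 °C to rt
Reagents that add atoms: chloromethyl methyl ether (MOMCl), COCCl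
Why: Williamson O-alkylation of the bis-phenoxide gives the bis-MOM ether, which serves as protecting group and as directing group for step 2.

Step 2
Reactants: 2 1,3-bis(methoxymethoxy)benzene
Product: 4 2-bromo-1,3-bis(methoxymethoxy)benzene, via aryllithium 3 (not isolated)
Conditions: n-BuLi (1.1 equiv), THF, 0 °C, 1 h; BrCH2CH2Br, −78 °C to rt
Reagents that add atoms: 1,2-dibromoethane, BrCCBr
Why: Directed ortho-metalation occurs only at C2 between the two chelating MOMO groups, and bromine transfer from 1,2-dibromoethane fixes the later C8 handle unambiguously.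

Step 3
Reactants: 4 2-bromo-1,3-bis(methoxymethoxy)benzene
Product: 6 4-bromo-3,5-bis(methoxymethoxy)phenol, via arylboronate 5 (not isolated)
Conditions: [Ir(OMe)(cod)]2 (1.5 mol %), dtbpy (3 mol %), B2pin2 (0.7 equiv), THF, 80 °C; then 30% H2O2, aq NaOH, 0 °C
Reagents that add atoms: hydrogen peroxide, OO
Why: Sterically governed iridium-catalysed C–H borylation attacks the only C–H without an ortho substituent (C5) and leaves C–Br intact, and peroxide oxidation (1,2-aryl shift from boron to oxygen) gives the phenol.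

Step 4
Reactants: 6 4-bromo-3,5-bis(methoxymethoxy)phenol
Product: 7 2-bromo-5-methoxy-1,3-bis(methoxymethoxy)benzene
Conditions: MeI, K2CO3, acetone, reflux
Reagents that add atoms: iodomethane, CI
Why: Williamson O-methylation of the only free phenol installs the future 5-OMe group.

Step 5
Reactants: 7 2-bromo-5-methoxy-1,3-bis(methoxymethoxy)benzene
Product: 8 2-bromo-5-methoxybenzene-1,3-diol
Conditions: 3 M HCl/MeOH, 50 °C
Reagents that add atoms: none
Why: Acid-catalysed acetal exchange removes both MOM groups so that the free resorcinol ring is activated for C-acylation.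

Step 6
Reactants: 8 2-bromo-5-methoxybenzene-1,3-diol
Product: 10 1-(3-bromo-2,4-dihydroxy-6-methoxyphenyl)ethan-1-one, via ketiminium chloride 9 (not isolated)
Conditions: MeCN, ZnCl2, HCl (g), Et2O, 0 °C; then H2O, 90 °C
Reagents that add atoms: acetonitrile, CC#N; water, O
Why: In this Houben–Hoesch acylation the nitrilium ion can only attack C4 (identical to C6 by symmetry, C2 being blocked by bromine), so after hydrolysis the acetyl group necessarily lies between OMe and OH.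

Step 7
Reactants: 10 1-(3-bromo-2,4-dihydroxy-6-methoxyphenyl)ethan-1-one
Product: 12 8-bromo-7-hydroxy-5-methoxy-4H-chromen-4-one, via enaminone 11 (not isolated)
Conditions: t-BuOCH(NMe2)2 (3 equiv), toluene, 80 °C; then conc. HCl, CH2Cl2, rt
Reagents that add atoms: tert-butoxybis(dimethylamino)methane (Bredereck's reagent), CN(C)C(OC(C)(C)C)N(C)C
Why: Enaminone condensation at the acetyl methyl group followed by acid-promoted conjugate addition of the chelated 2-OH and loss of dimethylamine (chromone synthesis) closes ring C, and this aminal ester cannot O-methylate the free phenol.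

Step 8
Reactants: 12 8-bromo-7-hydroxy-5-methoxy-4H-chromen-4-one
Product: 13 8-bromo-5-methoxy-7-(methoxymethoxy)-4H-chromen-4-one
Conditions: MOMCl (1.3 equiv), K2CO3, acetone, rt
Reagents that add atoms: chloromethyl methyl ether (MOMCl), COCCl
Why: O-alkylation of the acidic 7-OH gives a group that tolerates the later ortho-metalated stage.

Step 9
Reactants: 14 4-bromophenol
Product: 15 1-bromo-4-(methoxymethoxy)benzene
Conditions: NaH, MOMCl, DMF, 0 °C to rt
Reagents that add atoms: chloromethyl methyl ether (MOMCl), COCCl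
Why: Williamson O-alkylation protects the phenol for the organometallic steps.

Step 10
Reactants: 15 1-bromo-4-(methoxymethoxy)benzene
Product: 17 [4-(methoxymethoxy)phenyl]boronic acid, via aryllithium 16 (not isolated)
Conditions: n-BuLi, THF, −78 °C; B(OiPr)3, −78 °C to rt; 1 M HCl, 0 °C
Reagents that add atoms: triisopropyl borate, CC(C)OB(OC(C)C)OC(C)C; water, O
Why: Bromine–lithium exchange is faster than any MOM-directed deprotonation, and borylation of the aryllithium followed by mild hydrolysis gives the boronic acid.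

Step 11
Reactants: 13 8-bromo-5-methoxy-7-(methoxymethoxy)-4H-chromen-4-one; 17 [4-(methoxymethoxy)phenyl]boronic acid
Product: 18 (2S)-8-bromo-5-methoxy-7-(MOMO)-2-[4-(MOMO)phenyl]-2,3-dihydro-4H-chromen-4-one
Conditions: [Rh(OH)(cod)]2 (3 mol %), (S)-MeO-F12-BIPHEP (6.6 mol %), 17 (3 equiv), toluene/H2O 10:1, 30 °C
Reagents that add atoms: none
Why: In this Hayashi–Miyaura asymmetric 1,4-addition the arylrhodium species carbometalates C2=C3 from the face left open by the (S)-biaryl bisphosphine (same sense as (S)-BINAP giving (S)-3-arylcyclohexanones), which sets 2S, and the neutral conditions protonate the rhodium enolate without ring opening.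

Step 12
Reactants: 18 (2S)-8-bromo-5-methoxy-7-(MOMO)-2-[4-(MOMO)phenyl]-2,3-dihydro-4H-chromen-4-one
Product: 19 (2S,4S)-8-bromo-5-methoxy-7-(MOMO)-2-[4-(MOMO)phenyl]-3,4-dihydro-2H-chromen-4-ol
Conditions: NaBH4, MeOH/THF 1:1, 0 °C
Reagents that add atoms: none
Why: Borohydride reduction with axial hydride attack on the half-chair carrying an equatorial 2-aryl group gives the 2,4-cis (4S) alcohol, a centre that only masks C4 during the organometallic coupling and is removed again in step 23.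

Step 13
Reactants: 19 (2S,4S)-8-bromo-5-methoxy-7-(MOMO)-2-[4-(MOMO)phenyl]-3,4-dihydro-2H-chromen-4-ol
Product: 20 (2S,4S)-8-bromo-4-(TBSO)-5-methoxy-7-(MOMO)-2-[4-(MOMO)phenyl]chromane
Conditions: TBSCl, imidazole, DMAP (cat.), DMF, 40 °C
Reagents that add atoms: tert-butyldimethylsilyl chloride, CC(C)(C)[Si](C)(C)Cl
Why: Imidazole-promoted O-silylation gives a benzylic ether that is inert to t-BuLi and to the organocopper stage.

Step 14
Reactants: 15 1-bromo-4-(methoxymethoxy)benzene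
Product: 21 4-(methoxymethoxy)benzaldehyde
Conditions: Pd(OAc)2 (0.5 mol %), n-BuP(1-Ad)2 (1.5 mol %), TMEDA (1.0 equiv), CO/H2 1:1 (5 bar), toluene, 100 °C
Reagents that add atoms: carbon monoxide, [C-]#[O+]
Why: In this palladium-catalysed reductive carbonylation (formylation of an aryl bromide with synthesis gas) zerovalent palladium inserts into C–Br, CO insertion gives the acylpalladium bromide and hydrogenolysis with H2 releases the aldehyde while TMEDA takes up HBr; the MOM acetal is stable to these basic conditions.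

Step 15
Reactants: 22 4-iodophenol
Product: 23 1-iodo-4-(methoxymethoxy)benzene
Conditions: NaH, MOMCl, DMF, 0 °C to rt
Reagents that add atoms: chloromethyl methyl ether (MOMCl), COCCl
Why: Williamson O-alkylation protects the phenol while keeping the reactive C–I bond for the Heck step.

Step 16
Reactants: 23 1-iodo-4-(methoxymethoxy)benzene; 24 allyl alcohol
Product: 25 3-[4-(methoxymethoxy)phenyl]propanal
Conditions: Pd(OAc)2 (3 mol %), NaHCO3 (2.5 equiv), Bu4NCl (1 equiv), DMF, 40 °C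
Reagents that add atoms: none
Why: In this Heck reaction under Jeffery conditions, arylpalladium adds to the terminal carbon and β-hydride elimination toward the carbinol gives an enol that tautomerises to the saturated aldehyde.

Step 17
Reactants: 25 3-[4-(methoxymethoxy)phenyl]propanal
Product: 26 (3S)-1-[4-(methoxymethoxy)phenyl]hex-5-yn-3-ol
Conditions: allenylboronic acid pinacol ester (1.5 equiv), (R)-TRIP (10 mol %), 4 Å MS, toluene, 0 °C; aq NaHCO3
Reagents that add atoms: allenylboronic acid pinacol ester, C=C=CB1OC(C)(C)C(C)(C)O1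
Why: In this chiral phosphoric acid-catalysed propargylation the allenylboronate adds by SE2′ through a six-membered chair transition state held by the phosphate, and (R)-TRIP directs attack to the Re face of the aldehyde, which gives the 3S homopropargylic alcohol (the C5′ centre).

Step 18
Reactants: 26 (3S)-1-[4-(methoxymethoxy)phenyl]hex-5-yn-3-ol
Product: 27 tert-butyl({(3S)-1-[4-(methoxymethoxy)phenyl]hex-5-yn-3-yl}oxy)dimethylsilane
Conditions: TBSCl, imidazole, DMF, rt
Reagents that add atoms: tert-butyldimethylsilyl chloride, CC(C)(C)[Si](C)(C)Cl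
Why: O-silylation protects the carbinol against the borane, zinc and copper reagents that follow.

Step 19
Reactants: 27 tert-butyl({(3S)-1-[4-(methoxymethoxy)phenyl]hex-5-yn-3-yl}oxy)dimethylsilane; 21 4-(methoxymethoxy)benzaldehyde
Product: 30 (1R,2E,5S)-5-(TBSO)-1,7-bis[4-(MOMO)phenyl]hept-2-en-1-ol, via alkenylborane 28 (not isolated), via alkenylzinc 29 (not isolated)
Conditions: Cy2BH (1.05 equiv), toluene, 0 °C to rt; Me2Zn (1.2 equiv), −78 °C; (+)-MIB (5 mol %), 21 (0.85 equiv), −10 °C; aq NH4Cl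
Reagents that add atoms: none
Why: In this Oppolzer–Walsh sequence syn-hydroboration gives the E-alkenylborane, boron-to-zinc exchange gives the alkenylzinc, and the (+)-MIB zinc aminoalkoxide delivers it to the Re face of the aryl aldehyde (mirror image of the Si-face delivery of (−)-MIB), which sets 1R independently of the remote C5 centre.

Step 20
Reactants: 30 (1R,2E,5S)-5-(TBSO)-1,7-bis[4-(MOMO)phenyl]hept-2-en-1-ol
Product: 31 (1R,2E,5S)-5-(TBSO)-1,7-bis[4-(MOMO)phenyl]hept-2-en-1-yl pyridine-2-carboxylate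
Conditions: picolinic acid (1.5 equiv), DCC (1.5 equiv), DMAP (0.2 equiv), CH2Cl2, 0 °C to rt
Reagents that add atoms: pyridine-2-carboxylic acid (picolinic acid), OC(=O)c1ccccn1
Why: Steglich esterification acylates the carbinol oxygen under neutral conditions with retention at C1 and installs the chelating leaving group; the ester is used at once.

Step 21
Reactants: 20 (2S,4S)-8-bromo-4-(TBSO)-5-methoxy-7-(MOMO)-2-[4-(MOMO)phenyl]chromane; 31 (1R,2E,5S)-5-(TBSO)-1,7-bis[4-(MOMO)phenyl]hept-2-en-1-yl pyridine-2-carboxylate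
Product: 35 (2S,4S)-4-(TBSO)-8-{(1E,3S,5S)-5-(TBSO)-1,7-bis[4-(MOMO)phenyl]hept-1-en-3-yl}-5-methoxy-7-(MOMO)-2-[4-(MOMO)phenyl]chromane, via aryllithium 32 (not isolated), via arylmagnesium bromide 33 (not isolated), via bromomagnesium diarylcuprate 34 (not isolated)
Conditions: 20 (2.4 equiv), t-BuLi (4.8 equiv), THF, −78 °C; MgBr2·OEt2 (2.4 equiv), −78 to 0 °C; CuBr·SMe2 (1.2 equiv), −40 °C; then 31 (1.0 equiv), −40 to 0 °C; aq NH4Cl
Reagents that add atoms: none
Why: In this Kobayashi-type copper-mediated anti-SN2′ allylic substitution the magnesium-chelated picolinate directs the arylcopper to the γ-carbon anti to the leaving group, from the conformer with C1–H in the alkene plane, so the 1R,2E ester gives the 3S centre and a new E-styrene while joining the two halves.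

Step 22
Reactants: 35 (2S,4S)-4-(TBSO)-8-{(1E,3S,5S)-5-(TBSO)-1,7-bis[4-(MOMO)phenyl]hept-1-en-3-yl}-5-methoxy-7-(MOMO)-2-[4-(MOMO)phenyl]chromane
Product: 36 (2S,4S)-8-{(1E,3S,5S)-5-hydroxy-1,7-bis[4-(MOMO)phenyl]hept-1-en-3-yl}-5-methoxy-7-(MOMO)-2-[4-(MOMO)phenyl]-3,4-dihydro-2H-chromen-4-ol
Conditions: Bu4NF (4 equiv), THF, rt
Reagents that add atoms: none
Why: Fluoride-induced desilylation cleaves both silyl ethers, while the MOM acetals and the weakly acidic C3′–H are not touched.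

Step 23
Reactants: 36 (2S,4S)-8-{(1E,3S,5S)-5-hydroxy-1,7-bis[4-(MOMO)phenyl]hept-1-en-3-yl}-5-methoxy-7-(MOMO)-2-[4-(MOMO)phenyl]-3,4-dihydro-2H-chromen-4-ol
Product: 37 (2S)-8-{(1E,3S,5S)-5-hydroxy-1,7-bis[4-(MOMO)phenyl]hept-1-en-3-yl}-5-methoxy-7-(MOMO)-2-[4-(MOMO)phenyl]-2,3-dihydro-4H-chromen-4-one
Conditions: activated MnO2 (20 equiv), CH2Cl2, rt
Reagents that add atoms: none
Why: MnO2 oxidises only the electron-rich benzylic C4 carbinol, so the saturated C5′ alcohol and the styrene survive, and without base the C2 centre is not epimerised.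

Step 24
Reactants: 37 (2S)-8-{(1E,3S,5S)-5-hydroxy-1,7-bis[4-(MOMO)phenyl]hept-1-en-3-yl}-5-methoxy-7-(MOMO)-2-[4-(MOMO)phenyl]-2,3-dihydro-4H-chromen-4-one
Product: 39 (2S)-7-hydroxy-8-[(1E,3S,5S)-5-hydroxy-1,7-bis(4-hydroxyphenyl)hept-1-en-3-yl]-2-(4-hydroxyphenyl)-5-methoxy-2,3-dihydro-4H-chromen-4-one, via pentakis(trimethylsilyl) ether 38 (not isolated)
Conditions: Me3SiOTf (10 equiv), 2,2′-bipyridyl (15 equiv), CH2Cl2, 0 °C to rt; then H2O, rt
Reagents that add atoms: none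
Why: In this Fujioka aromatic MOM cleavage the silyl triflate–bipyridyl pair turns each ArOCH2OMe into ArOSiMe3 and an N-(methoxymethyl)bipyridinium salt under buffered non-protic conditions and water then hydrolyses the silyl ethers, which spares the acid-labile hydroxystyryl unit and the base-labile C2 centre.

**Compound list**
1 | resorcinol (benzene-1,3-diol) | Oc1cccc(O)c1 | starting material
2 | 1,3-bis(methoxymethoxy)benzene | COCOc1cccc(OCOC)c1 | intermediate
3 | [2,6-bis(methoxymethoxy)phenyl]lithium | [Li]c1c(OCOC)cccc1OCOC | intermediate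
4 | 2-bromo-1,3-bis(methoxymethoxy)benzene | COCOc1cccc(OCOC)c1Br | intermediate
5 | 2-[4-bromo-3,5-bis(methoxymethoxy)phenyl]-4,4,5,5-tetramethyl-1,3,2-dioxaborolane | COCOc1cc(B2OC(C)(C)C(C)(C)O2)cc(OCOC)c1Br | intermediate
6 | 4-bromo-3,5-bis(methoxymethoxy)phenol | COCOc1cc(O)cc(OCOC)c1Br | intermediate
7 | 2-bromo-5-methoxy-1,3-bis(methoxymethoxy)benzene | COCOc1cc(OC)cc(OCOC)c1Br | intermediate
8 | 2-bromo-5-methoxybenzene-1,3-diol | COc1cc(O)c(Br)c(O)c1 | intermediate
9 | 1-(3-bromo-2,4-dihydroxy-6-methoxyphenyl)ethan-1-iminium chloride | COc1cc(O)c(Br)c(O)c1C(C)=[NH2+].[Cl-] | intermediate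
10 | 1-(3-bromo-2,4-dihydroxy-6-methoxyphenyl)ethan-1-one | COc1cc(O)c(Br)c(O)c1C(C)=O | intermediate
11 | (2E)-1-(3-bromo-2,4-dihydroxy-6-methoxyphenyl)-3-(dimethylamino)prop-2-en-1-one | COc1cc(O)c(Br)c(O)c1C(=O)/C=C/N(C)C | intermediate
12 | 8-bromo-7-hydroxy-5-methoxy-4H-chromen-4-one | COc1cc(O)c(Br)c2occc(=O)c12 | intermediate
13 | 8-bromo-5-methoxy-7-(methoxymethoxy)-4H-chromen-4-one | COc1cc(OCOC)c(Br)c2occc(=O)c12 | intermediate
14 | 4-bromophenol | Oc1ccc(Br)cc1 | starting material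
15 | 1-bromo-4-(methoxymethoxy)benzene | COCOc1ccc(Br)cc1 | intermediate
16 | [4-(methoxymethoxy)phenyl]lithium | [Li]c1ccc(OCOC)cc1 | intermediate
17 | [4-(methoxymethoxy)phenyl]boronic acid | COCOc1ccc(B(O)O)cc1 | intermediate
18 | (2S)-8-bromo-5-methoxy-7-(MOMO)-2-[4-(MOMO)phenyl]-2,3-dihydro-4H-chromen-4-one | COc1cc(OCOC)c(Br)c2c1C(=O)C[C@@H](c1ccc(OCOC)cc1)O2 | intermediate
19 | (2S,4S)-8-bromo-5-methoxy-7-(MOMO)-2-[4-(MOMO)phenyl]-3,4-dihydro-2H-chromen-4-ol (2,4-cis) | COc1cc(OCOC)c(Br)c2c1[C@@H](O)C[C@@H](c1ccc(OCOC)cc1)O2 | intermediate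
20 | (2S,4S)-8-bromo-4-(TBSO)-5-methoxy-7-(MOMO)-2-[4-(MOMO)phenyl]chromane | COc1cc(OCOC)c(Br)c2c1[C@@H](O[Si](C)(C)C(C)(C)C)C[C@@H](c1ccc(OCOC)cc1)O2 | intermediate
21 | 4-(methoxymethoxy)benzaldehyde | COCOc1ccc(C=O)cc1 | intermediate
22 | 4-iodophenol | Oc1ccc(I)cc1 | starting material
23 | 1-iodo-4-(methoxymethoxy)benzene | COCOc1ccc(I)cc1 | intermediate
24 | allyl alcohol (prop-2-en-1-ol) | C=CCO | starting material
25 | 3-[4-(methoxymethoxy)phenyl]propanal | COCOc1ccc(CCC=O)cc1 | intermediate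
26 | (3S)-1-[4-(methoxymethoxy)phenyl]hex-5-yn-3-ol | COCOc1ccc(CC[C@H](O)CC#C)cc1 | intermediate
27 | tert-butyl({(3S)-1-[4-(methoxymethoxy)phenyl]hex-5-yn-3-yl}oxy)dimethylsilane | COCOc1ccc(CC[C@H](O[Si](C)(C)C(C)(C)C)CC#C)cc1 | intermediate
28 | dicyclohexyl{(1E,4S)-4-(TBSO)-6-[4-(MOMO)phenyl]hex-1-en-1-yl}borane | COCOc1ccc(CC[C@H](O[Si](C)(C)C(C)(C)C)C/C=C/B(C2CCCCC2)C2CCCCC2)cc1 | intermediate
29 | {(1E,4S)-4-(TBSO)-6-[4-(MOMO)phenyl]hex-1-en-1-yl}(methyl)zinc | COCOc1ccc(CC[C@H](O[Si](C)(C)C(C)(C)C)C/C=C/[Zn]C)cc1 | intermediate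
30 | (1R,2E,5S)-5-(TBSO)-1,7-bis[4-(MOMO)phenyl]hept-2-en-1-ol | COCOc1ccc(CC[C@H](O[Si](C)(C)C(C)(C)C)C/C=C/[C@@H](O)c2ccc(OCOC)cc2)cc1 | intermediate
31 | (1R,2E,5S)-5-(TBSO)-1,7-bis[4-(MOMO)phenyl]hept-2-en-1-yl pyridine-2-carboxylate | COCOc1ccc(CC[C@H](O[Si](C)(C)C(C)(C)C)C/C=C/[C@@H](OC(=O)c2ccccn2)c2ccc(OCOC)cc2)cc1 | intermediate
32 | Fl-lithium (8-lithio analogue of 20) | COc1cc(OCOC)c([Li])c2c1[C@@H](O[Si](C)(C)C(C)(C)C)C[C@@H](c1ccc(OCOC)cc1)O2 | intermediate
33 | Fl-magnesium bromide | COc1cc(OCOC)c([Mg]Br)c2c1[C@@H](O[Si](C)(C)C(C)(C)C)C[C@@H](c1ccc(OCOC)cc1)O2 | intermediate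
34 | bromomagnesium bis(Fl)cuprate | [Mg+]Br.[Cu-](c1c(OCOC)cc(OC)c2c1O[C@H](c1ccc(OCOC)cc1)C[C@@H]2O[Si](C)(C)C(C)(C)C)c1c(OCOC)cc(OC)c2c1O[C@H](c1ccc(OCOC)cc1)C[C@@H]2O[Si](C)(C)C(C)(C)C | intermediate
35 | (2S,4S)-4-(TBSO)-8-{(1E,3S,5S)-5-(TBSO)-1,7-bis[4-(MOMO)phenyl]hept-1-en-3-yl}-5-methoxy-7-(MOMO)-2-[4-(MOMO)phenyl]chromane | COc1cc(OCOC)c([C@H](/C=C/c2ccc(OCOC)cc2)C[C@@H](O[Si](C)(C)C(C)(C)C)CCc2ccc(OCOC)cc2)c2c1[C@@H](O[Si](C)(C)C(C)(C)C)C[C@@H](c1ccc(OCOC)cc1)O2 | intermediate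
36 | (2S,4S)-8-{(1E,3S,5S)-5-hydroxy-1,7-bis[4-(MOMO)phenyl]hept-1-en-3-yl}-5-methoxy-7-(MOMO)-2-[4-(MOMO)phenyl]-3,4-dihydro-2H-chromen-4-ol | COc1cc(OCOC)c([C@H](/C=C/c2ccc(OCOC)cc2)C[C@@H](O)CCc2ccc(OCOC)cc2)c2c1[C@@H](O)C[C@@H](c1ccc(OCOC)cc1)O2 | intermediate
37 | (2S)-8-{(1E,3S,5S)-5-hydroxy-1,7-bis[4-(MOMO)phenyl]hept-1-en-3-yl}-5-methoxy-7-(MOMO)-2-[4-(MOMO)phenyl]-2,3-dihydro-4H-chromen-4-one | COc1cc(OCOC)c([C@H](/C=C/c2ccc(OCOC)cc2)C[C@@H](O)CCc2ccc(OCOC)cc2)c2c1C(=O)C[C@@H](c1ccc(OCOC)cc1)O2 | intermediate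
38 | (2S)-5-methoxy-7-(TMSO)-8-{(1E,3S,5S)-5-(TMSO)-1,7-bis[4-(TMSO)phenyl]hept-1-en-3-yl}-2-[4-(TMSO)phenyl]-2,3-dihydro-4H-chromen-4-one | COc1cc(O[Si](C)(C)C)c([C@H](/C=C/c2ccc(O[Si](C)(C)C)cc2)C[C@@H](O[Si](C)(C)C)CCc2ccc(O[Si](C)(C)C)cc2)c2c1C(=O)C[C@@H](c1ccc(O[Si](C)(C)C)cc1)O2 | intermediate
39 | (2S)-7-hydroxy-8-[(1E,3S,5S)-5-hydroxy-1,7-bis(4-hydroxyphenyl)hept-1-en-3-yl]-2-(4-hydroxyphenyl)-5-methoxy-2,3-dihydro-4H-chromen-4-one (CNP0191649.2) | COc1cc(O)c([C@H](/C=C/c2ccc(O)cc2)C[C@@H](O)CCc2ccc(O)cc2)c2c1C(=O)C[C@@H](c1ccc(O)cc1)O2 | target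

**Step count and risks**
Total steps: 24. Longest linear sequence: 15 (steps 1–8, 11–13, 21–24, from resorcinol).

Steps most likely to fail:

Step 21. The arylcopper reagent is flanked by two oxygen substituents and is hindered, and the electron-rich benzylic picolinate can ionise, which would erode the 1,3-chirality transfer or give α-attack. Only one aryl group of 34 is transferred; the other is recovered as the 8-H flavan. Fallback: build the C3′ centre by substrate-controlled conjugate addition to a lactone instead of allylic substitution. It sets out from 26 (and uses 20 and 15, already in hand) and comes back at 35. The dianion of 26 (n-BuLi, 2 equiv, THF, −78 °C) is carboxylated with CO2 to (5S)-5-hydroxy-7-[4-(MOMO)phenyl]hept-2-ynoic acid F1. Semihydrogenation (H2, Pd/CaCO3 poisoned with Pb(OAc)2, quinoline) and lactonisation (PPTS, toluene) give (6S)-6-{2-[4-(MOMO)phenyl]ethyl}-5,6-dihydro-2H-pyran-2-one F2. Cuprate 34 (made from 20 as in step 21) with Me3SiCl adds 1,4 anti to the C6 side chain and gives the trans lactone (4S,6S)-4-Fl-6-{2-[4-(MOMO)phenyl]ethyl}oxan-2-one F3, which already has the 3S,5S relationship of the target. Aryllithium 16 (from 15) opens the lactone at −78 °C to (3S,5S)-3-Fl-5-hydroxy-1,7-bis[4-(MOMO)phenyl]heptan-1-one F4. TBSCl/imidazole gives (3S,5S)-3-Fl-5-(TBSO)-1,7-bis[4-(MOMO)phenyl]heptan-1-one F5. KN(SiMe3)2 and PhNTf2 trap the Z-enolate as (1Z,3S,5S)-3-Fl-5-(TBSO)-1,7-bis[4-(MOMO)phenyl]hept-1-en-1-yl trifluoromethanesulfonate F6. Pd(OAc)2/PPh3 with HCO2H and Et3N replaces the triflate by hydrogen with retention, which gives the E-styrene 35.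

Step 11. Chromones are poor acceptors, the 5-OMe group lowers the electrophilicity further, the product can undergo 1,2-addition, and the sense and level of induction on this 8-bromo substrate are untested. Fallback: make the flavanone racemic and set C2 by a reductive kinetic resolution. It sets out from 10 (and uses 21) and comes back at 19. Selective alkylation of the non-chelated 4-OH of 10 (MOMCl, K2CO3, 1 equiv) gives 1-[3-bromo-2-hydroxy-6-methoxy-4-(MOMO)phenyl]ethan-1-one F7. Claisen–Schmidt condensation with 21 (KOH, EtOH) gives (2E)-1-[3-bromo-2-hydroxy-6-methoxy-4-(MOMO)phenyl]-3-[4-(MOMO)phenyl]prop-2-en-1-one F8. Oxa-Michael ring closure (NaOAc, EtOH, reflux) gives racemic 8-bromo-5-methoxy-7-(MOMO)-2-[4-(MOMO)phenyl]-2,3-dihydro-4H-chromen-4-one F9. Noyori transfer hydrogenation with RuCl[(S,S)-TsDPEN](p-cymene) in HCO2H/Et3N reduces the 2S enantiomer (hydride anti to the aryl group, 4S) to 19. The 2R ketone is left behind, separated, and can be racemised with base and recycled.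

Step 17. Organocatalytic propargylation of an unbranched aliphatic aldehyde may stop at about 80–90% ee, which would give diastereomer mixtures after step 19. Fallback: set C5′ by asymmetric hydrogenation instead of asymmetric C–C bond formation. It sets out from 25 and comes back at 27. Roskamp homologation (ethyl diazoacetate, SnCl2, CH2Cl2) gives ethyl 5-[4-(MOMO)phenyl]-3-oxopentanoate F10. Noyori hydrogenation with RuCl2[(S)-BINAP] and H2 in EtOH gives ethyl (3S)-3-hydroxy-5-[4-(MOMO)phenyl]pentanoate F11. TBSCl/imidazole gives ethyl (3S)-3-(TBSO)-5-[4-(MOMO)phenyl]pentanoate F12. i-Bu2AlH at −78 °C gives (3S)-3-(TBSO)-5-[4-(MOMO)phenyl]pentanal F13. Ohira–Bestmann homologation (dimethyl (1-diazo-2-oxopropyl)phosphonate, K2CO3, MeOH) gives alkyne 27.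

**Further compounds**
F1 | step 21 | (5S)-5-hydroxy-7-[4-(MOMO)phenyl]hept-2-ynoic acid | COCOc1ccc(CC[C@H](O)CC#CC(O)=O)cc1
F2 | step 21 | (6S)-6-{2-[4-(MOMO)phenyl]ethyl}-5,6-dihydro-2H-pyran-2-one | COCOc1ccc(CC[C@H]2CC=CC(=O)O2)cc1
F3 | step 21 | (4S,6S)-4-Fl-6-{2-[4-(MOMO)phenyl]ethyl}oxan-2-one | COCOc1ccc(CC[C@H]2C[C@H](c3c(OCOC)cc(OC)c4c3O[C@H](c3ccc(OCOC)cc3)C[C@@H]4O[Si](C)(C)C(C)(C)C)CC(=O)O2)cc1
F4 | step 21 | (3S,5S)-3-Fl-5-hydroxy-1,7-bis[4-(MOMO)phenyl]heptan-1-one | COCOc1ccc(CC[C@H](O)C[C@H](c3c(OCOC)cc(OC)c4c3O[C@H](c3ccc(OCOC)cc3)C[C@@H]4O[Si](C)(C)C(C)(C)C)CC(=O)c2ccc(OCOC)cc2)cc1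
F5 | step 21 | (3S,5S)-3-Fl-5-(TBSO)-1,7-bis[4-(MOMO)phenyl]heptan-1-one | COCOc1ccc(CC[C@H](O[Si](C)(C)C(C)(C)C)C[C@H](c3c(OCOC)cc(OC)c4c3O[C@H](c3ccc(OCOC)cc3)C[C@@H]4O[Si](C)(C)C(C)(C)C)CC(=O)c2ccc(OCOC)cc2)cc1
F6 | step 21 | (1Z,3S,5S)-3-Fl-5-(TBSO)-1,7-bis[4-(MOMO)phenyl]hept-1-en-1-yl trifluoromethanesulfonate | COCOc1ccc(CC[C@H](O[Si](C)(C)C(C)(C)C)C[C@H](c3c(OCOC)cc(OC)c4c3O[C@H](c3ccc(OCOC)cc3)C[C@@H]4O[Si](C)(C)C(C)(C)C)/C=C(\OS(=O)(=O)C(F)(F)F)c2ccc(OCOC)cc2)cc1
F7 | step 11 | 1-[3-bromo-2-hydroxy-6-methoxy-4-(MOMO)phenyl]ethan-1-one | COc1cc(OCOC)c(Br)c(O)c1C(C)=O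
F8 | step 11 | (2E)-1-[3-bromo-2-hydroxy-6-methoxy-4-(MOMO)phenyl]-3-[4-(MOMO)phenyl]prop-2-en-1-one | COc1cc(OCOC)c(Br)c(O)c1C(=O)/C=C/c1ccc(OCOC)cc1
F9 | step 11 | racemic 8-bromo-5-methoxy-7-(MOMO)-2-[4-(MOMO)phenyl]-2,3-dihydro-4H-chromen-4-one | COc1cc(OCOC)c(Br)c2c1C(=O)CC(c1ccc(OCOC)cc1)O2
F10 | step 17 | ethyl 5-[4-(MOMO)phenyl]-3-oxopentanoate | CCOC(=O)CC(=O)CCc1ccc(OCOC)cc1
F11 | step 17 | ethyl (3S)-3-hydroxy-5-[4-(MOMO)phenyl]pentanoate | CCOC(=O)C[C@@H](O)CCc1ccc(OCOC)cc1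
F12 | step 17 | ethyl (3S)-3-(TBSO)-5-[4-(MOMO)phenyl]pentanoate | CCOC(=O)C[C@@H](O[Si](C)(C)C(C)(C)C)CCc1ccc(OCOC)cc1
F13 | step 17 | (3S)-3-(TBSO)-5-[4-(MOMO)phenyl]pentanal | O=CC[C@@H](O[Si](C)(C)C(C)(C)C)CCc1ccc(OCOC)cc1
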